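(The data were generated by integration for substances that don't exist; scatter was added.)

1.74 was the factor, as read from scattered readings, by which the rate in oak outran that in elm at about the same product, 11.8 %, on 1.50 times the catalyst. That factor was more than the ratio of the charges, so I supposed that both flasks had lost the same amount of catalyst at the same product. On that supposition I reckoned that elm had lost 32.8 % of its charge. I read 0.139 as the catalyst price, the moles of catalyst lost per mole of left-handed product made. At that price I reckoned that elm's 13.4 % had cost 37.1 % of its catalyst and oak's 18.2 % had cost 33.6 % of its larger charge.

| flask | left-handed substrate | right-handed substrate | coupling partner | free catalyst | remark |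
|---|---|---|---|---|---|
| elm | 0.050 M | 0.050 M | 1 equiv | 10 mol% | the very flask that is asked about, followed so far |
| oak | 0.050 M | 0.050 M | 1 equiv | 15 mol% | run made earlier |
| flask | 0.050 M | 0.050 M | 1.00 equiv | 10 mol% |  |

- elm (time / min: left-handed product / %): 2.00: 5.0; 4.00: 9.5; 6.00: 11.3; 8.00: 13.4
- oak (time / min: left-handed product / %): 1.00: 4.7; 3.00: 10.5; 5.00: 13.9; 8.00: 18.2

(readings scatter by 0.5 percentage points)

- apparent order in coupling partner when 10 % of the left-handed substrate and right-handed substrate together are converted (percent change of the rate of making left-handed product for one percent more coupling partner charged)
- factor on the rate of making left-handed product when 10 % of the left-handed substrate and right-handed substrate together are converted if free catalyst is charged twice over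

- free catalyst is single-handed; left-handed substrate and right-handed substrate are mirror images of each other, charged as a racemate, each of them at the stated concentration
- no earlier run changes the charge of coupling partner; that part of a forecast is a guess

The flask asked about is elm. At the conversion in question my price left 72.3 % of its catalyst free. I took a doubled charge to pay the same amount, so I reckoned a factor of 2.38. No run changed the coupling partner, so I had no reading of its order. The forecast differed from my factor: it gave 2.2 and an order of 0.5, holding that “the rate scales roughly as catalyst^1.1”.

The flask gave 2.62 for the doubling and 1.4 for the order.

    coupling partner + free catalyst + right-handed substrate → free catalyst + right-handed product (k = 14.0 M⁻² min⁻¹)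
    coupling partner + free catalyst + left-handed substrate → free catalyst + left-handed product (k = 300 M⁻² min⁻¹)
    coupling partner + free catalyst → spent catalyst (k = 2.50 M⁻¹ min⁻¹)
    coupling partner ⇌ dormant form (K = 2.80, k = 0.0110 min⁻¹)

In the flask, at 4.10 min, free catalyst stood at 64.8 % of the charge, which I reckoned as a price of about 0.176 and, by my rule, a factor of 2.54 for a doubled charge. At the flask's charged left-handed substrate, free catalyst with coupling partner went to left-handed product 6.00 times as fast as to spent catalyst. On oak, I reckoned with that price 76.6 % of the catalyst free at the same conversion.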